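## The problem

The target is a (3R)-5,7-dimethoxyphthalide whose C3 is tied by an unbranched hexamethylene chain to C2 of a 7-methyl-1,6-dioxaspiro[4.4]nonane of configuration 2S,5R,7S. Ring A is taken as O1, C2 (chain-bearing), C3, C4 and the spiro carbon C5; ring B as C5, O6, C7 (methyl-bearing), C8 and C9. The four stereocentres fall into two groups that cannot influence each other: the lactone C3 lies six methylene groups from the spiroketal, must be set by a reagent, and must be set cleanly because epimers differing only at so remote a centre cannot be counted on to separate. C2 and C7 are ordinary secondary carbinol carbons and can be bought as such. The spiro carbon C5 is the difficult one: in a [4.4] spiroketal both epimers have the same anomeric stabilisation, and the C2 and C7 substituents are too far apart to tip the balance, so acid-mediated ketalisation returns both. C5 therefore has to be fixed kinetically, and once fixed the molecule must not meet Brønsted or Lewis acids again; the lactone must also be spared strong nucleophiles and benzylic hydrogenolysis, and the electron-rich arene electrophiles. The opening is that C5 carries, besides its two oxygens, the ring A carbon C4: if the ring A carbon C3 is for a time a carbonyl group, ring A is a furan-3-one, and its C4–C5 bond is the bond a carbene at C4 would make by inserting into the C–H bond of a ring B 2-alkoxytetrahydrofuran acetal five atoms away. Since insertion puts carbon where hydrogen was, a separable acetal configuration would be carried unchanged into the spiro centre.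

## Retrosynthesis

**Lactone (25 from 23).** The acyl–oxygen bond of the lactone and the C3–H bond are cut, which leads through hydroxy ester 24 to keto ester 23. The neighbouring cut, C3–aryl by adding an aryl metal to an aliphatic aldehyde, would need an enantioselective arylation of an unbranched aldehyde. The known cobalt-catalysed coupling of 2-iodobenzoates with aldehydes (CoI2 with a chiral diphosphine, zinc dust as reductant) would in addition run hot in the presence of ZnI2, a Lewis acid that endangers C5. Reduction of an aryl alkyl ketone with RuCl[(R,R)-TsDPEN](p-cymene) and formate is better established, and for 2-acylbenzoates it is known to end in the phthalide. Precursor 23 has one stereocentre and one ring fewer. The forward step must deliver hydride to one face under non-acidic conditions.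

**Ketone (23 from 16, 21 and CO).** Both bonds at the ketone carbon are cut, giving alkene 16 (through borane 22), iodo ester 21 and carbon monoxide. Taking the carbonyl carbon from CO means the precious fragment needs only a terminal alkene and no acyl activation. The alternative (oxidative cleavage of a longer alkene, oxidation, activation as an acid chloride) costs three more steps on the spiroketal and passes through HCl-generating chemistry. Precursor 16 has no arene and three stereocentres; 21 is achiral. The forward reaction needs anti-Markovnikov hydroboration and CO insertion faster than direct coupling.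

**Arene (21 from 17).** The ester is traced through acid 20 and aldehyde 19 (iminium salt 18) to 1-iodo-3,5-dimethoxybenzene 17 by removing one formyl carbon. Formylation is asked to go ortho to iodine rather than between the methoxy groups.

**Removal of the C3 oxygen (16 from 12).** The two C3–H bonds of 16 are traced through xanthate 15 (salt 14) and alcohol 13 to ketone 12. The carbonyl group exists only because it makes the carbene; it is removed by a radical deoxygenation because the ionic alternatives (thioketal, hydrazone) need acid or hot base, either of which would open the beta-alkoxy ketone or equilibrate C5.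

**Spiro C–C bond (12 from 11).** The C4–C5 bond of ring A is cut to give diazoketone 11, in which C5 is the acetal carbon of a trans-2-alkoxy-5-methyltetrahydrofuran. Against C–O disconnections at C5 this cut has the advantage that the configuration at C5 is not decided under equilibrating conditions. It removes one ring and turns a quaternary stereocentre into a tertiary acetal centre that can be separated and recycled. The forward reaction must insert with retention and must prefer the acetal C–H bond over the chain C–H bonds and over the ring B oxygen lone pair.

**Diazoketone (11 from 8).** The bond between the carbonyl carbon and the diazo carbon is cut, leading through mixed anhydride 10 and potassium salt 9 to ester 8. The carboxylate is used instead of the free acid so that the acetal never sits next to a proton source.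

**Acetal (8 from 4 and 7).** The exocyclic acetal C–O bond is cut to hydroxy ester 4 and lactol acetate 7. The oxocarbenium ion is expected to be captured from both faces, so this step is asked only for a separable mixture whose unwanted anomer can be re-equilibrated.

**Building blocks.** Hydroxy ester 4 is cut at C3–C4 to methyl (S)-glycidate 2 and the Grignard reagent 3 from 5-bromopent-1-ene 1; this gives the alpha-hydroxy ester in one step at the correct oxidation level. An epoxyalkene/kinetic-resolution/silylation/oxidation sequence would need about three more steps and pass through an epimerisable alpha-alkoxy aldehyde. Acetate 7 comes from (S)-gamma-valerolactone 5 through aluminium lactolate 6; the lactone supplies C7.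

## Roads not taken

Alternative 1: The cut is made at both CH2–CH2 bonds flanking the ketal carbon. Acetone N,N-dimethylhydrazone A1 would be lithiated with n-BuLi and alkylated in one flask with (S)-propylene oxide A2 and then with (S)-1,2-epoxydec-9-ene A3 to give the dihydroxy hydrazone A4, which on hydrolysis would close to the oct-7-enyl spiroketal A5. It builds the whole spiroketal carbon skeleton with C2 and C7 in place in one operation, from cheap epoxides and by known chemistry. Spiroketal alkene A5 stands at the same stage as 16 and is reached in roughly three steps where the chosen plan needs nine, so in step count and reliability this road is clearly better. Its weak point is C5: ketalisation is thermodynamic and the [4.4] system has no bias, so A5 would form as both C5 epimers, to be separated at a late, non-polar stage with one of them recycled. The chosen plan also has an unselective step (the acetal of 8), but it places the mixture early on cheap material. What it sets against the shorter road is a spiro centre defined by a kinetic, stereoretentive bond formation. Alternative 1 is kept as the fallback for the key step.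

Alternative 2: The benzene ring is cut at C3a–C4 and C7–C7a. The silyloxy ynoate A6, which carries the finished spiroketal chain, and 1,3-dimethoxy-1-(trimethylsilyloxy)buta-1,3-diene A7 would combine in a thermal Diels–Alder reaction and aromatise to the salicylate A8. O-Methylation, desilylation and lactonisation would follow. The oxygenation pattern is placed without ambiguity and no haloarene is needed. The carbinol centre of A6 could be set by asymmetric reduction at the alkynyl ketone oxidation level, which is at least as selective as reducing hindered keto ester 23. Against it: A6 needs four or five steps on the spiroketal fragment; the cycloaddition needs heat and the moisture-sensitive diene A7 while the acid-labile spiroketal is present; and three more steps follow A8. The road also says nothing about C5. The chosen plan spends two steps on the precious fragment after the spiroketal is made; in control of the lactone centre alternative 2 is equal or better.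

Alternative 3: Both C–O bonds of ring A and ring B are cut at the late stage. The keto allylic diol A9 (drawn with the S allylic carbinol that a syn SN2′ course is taken to require) would close to the five-membered hemiketal A10, whose hydroxyl would add in SN2′ fashion to the allylic alcohol under PdCl2(MeCN)2 (divalent palladium) to give the 2-alkenyl spiroketal phthalide A11. Hydrogenation of the alkene of A11 would finish the synthesis. The merits are mildness, convergence with the phthalide already in place, and C2 set by chirality transfer from an easily made allylic alcohol. The weak point is again C5: the two epimers of A10 interconvert and nothing in the structure makes one cyclise faster, and the palladium salt is itself a Lewis acid able to equilibrate A11. A further stereocentre has to be made only to be transferred, and the final hydrogenation sits next to an allylic and a benzylic C–O bond. The chosen plan is longer and rests on an untested insertion, but it addresses the spiro carbon directly. Alternative 3 is better in convergence and avoids diazo compounds.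

Key step: step 6

Assumption: "trans" and "cis" for the ring B acetals refer to the exocyclic alkoxy group and the methyl group. From 12 onwards every work-up and chromatography is kept neutral or basic (triethylamine-washed silica).

## Route

Step 1
Reactants: 1 5-bromopent-1-ene; 2 methyl (2S)-oxirane-2-carboxylate (methyl (S)-glycidate)
Product: 4 methyl (2S)-2-hydroxyoct-7-enoate, via pent-4-enylmagnesium bromide 3 (not isolated)
Conditions: Mg, THF, rt; then CuI (10 mol%), 2, THF, −78 → −30 °C
Reagents that add atoms: none
Why: Copper-catalysed Grignard opening of a terminal epoxide: the organocopper species from 3 and CuI should attack the unsubstituted C3 of the glycidate in an SN2 sense faster than the Grignard reagent adds to the ester at low temperature; C2 of 2 is not touched, so its S configuration becomes that of the carbinol carbon (the later ring A C2).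

Step 2
Reactants: 5 (S)-gamma-valerolactone
Product: 7 (5S)-5-methyltetrahydrofuran-2-yl acetate (both anomers), via diisobutylaluminium lactolate 6 (not isolated)
Conditions: i-Bu2AlH, CH2Cl2, −78 °C; then pyridine, DMAP, Ac2O, −78 → 0 °C
Reagents that add atoms: acetic anhydride, CC(=O)OC(C)=O
Why: Reductive acetylation of a lactone: i-Bu2AlH adds once at −78 °C to give the stable aluminium hemiacetal 6, which is acetylated in the same flask before it can open to the hydroxy aldehyde; the methyl-bearing carbon is untouched, and the new anomeric centre is of no consequence because it is flattened in step 3.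

Step 3
Reactants: 4 methyl (2S)-2-hydroxyoct-7-enoate; 7 (5S)-5-methyltetrahydrofuran-2-yl acetate
Product: 8 methyl (2S)-2-{[(2S,5S)-5-methyltetrahydrofuran-2-yl]oxy}oct-7-enoate (trans acetal)
Conditions: TMSOTf (5 mol%), 4 Å MS, CH2Cl2, −78 → −40 °C; Et3N; chromatography on Et3N-washed silica
Reagents that add atoms: none
Why: Lewis-acid-catalysed acetal exchange: TMSOTf ionises the anomeric acetate to the five-membered oxocarbenium ion, which the secondary hydroxyl of 4 captures from either face, so both anomers are expected without strong bias. The trans (2S,5S) acetal 8 is to be isolated by chromatography and assigned by NOE (acetal hydrogen and C5 hydrogen on opposite faces), and the cis anomer is returned to the same acid for re-equilibration.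

Step 4
Reactants: 8 methyl (2S)-2-{[(2S,5S)-5-methyltetrahydrofuran-2-yl]oxy}oct-7-enoate
Product: 9 potassium (2S)-2-{[(2S,5S)-5-methyltetrahydrofuran-2-yl]oxy}oct-7-enoate
Conditions: KOSiMe3, THF, 0 °C → rt; evaporation
Reagents that add atoms: potassium trimethylsilanolate, C[Si](C)(C)[O-].[K+]
Why: Anhydrous ester cleavage with potassium trimethylsilanolate gives the carboxylate salt directly, so the acid-labile acetal never meets a free carboxylic acid that could re-open it and scramble the anomeric centre; the silanolate is too weak a base to deprotonate the alkoxy-substituted alpha carbon at a useful rate.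

Step 5
Reactants: 9 potassium (2S)-2-{[(2S,5S)-5-methyltetrahydrofuran-2-yl]oxy}oct-7-enoate
Product: 11 (3S)-1-diazo-3-{[(2S,5S)-5-methyltetrahydrofuran-2-yl]oxy}non-8-en-2-one, via isobutyl carbonic mixed anhydride 10 (not isolated)
Conditions: i-BuOCOCl, N-methylmorpholine (cat.), THF, −20 °C; then CH2N2, Et2O, 0 °C → rt
Reagents that add atoms: diazomethane, C=[N+]=[N-]
Why: Acylation of diazomethane as in the first stage of an Arndt–Eistert sequence: the carboxylate gives the mixed carbonic anhydride 10, which diazomethane attacks at the more electrophilic acyl carbon; loss of isobutyl carbonate and a proton gives the diazoketone under conditions that are never acidic, and neither the acetal nor the alpha stereocentre takes part.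

Step 6
Reactants: 11 (3S)-1-diazo-3-{[(2S,5S)-5-methyltetrahydrofuran-2-yl]oxy}non-8-en-2-one
Product: 12 (2S,5R,7S)-2-(hex-5-en-1-yl)-7-methyl-1,6-dioxaspiro[4.4]nonan-3-one
Conditions: Rh2(OAc)4 (2 mol%), CH2Cl2 (high dilution), rt, slow addition of 11; filtration through neutral alumina
Reagents that add atoms: none
Why: Proposed new method: Rh2(OAc)4 (each rhodium divalent) should expel N2 from 11 to give an electrophilic rhodium carbene that reaches the acetal C–H bond of ring B through a six-centre array (carbene carbon, C=O, C3, O, acetal carbon, H) and inserts through a hydride-transfer-like three-centre transition state to make the C4–C5 bond; the closest known reactions are the Rh2(OAc)4-catalysed 1,5 C–H insertion of alpha-alkoxy diazoketones next to an ether oxygen, which gives tetrahydrofuran-3-ones, and the stereoretentive insertion of rhodium carbenes into anomeric C–H bonds of glycosides, but an acetal whose own exocyclic oxygen carries the tether is not known to have been used to create a spiroketal carbon. Ring A closes as a five-membered ring by C–C bond formation between the former diazo carbon and the former acetal carbon (a 1,5 insertion, the atoms O, C3 and C2 of the tether completing the ring). The only new stereocentre, spiro C5, is controlled by the configuration of the acetal carbon of 11: the new C–C bond takes the place of the hydrogen, so the trans (2S,5S) acetal should become 5R, while C2 (from 2) and C7 (from 5) are untouched. Even if the bond forms stepwise by hydride transfer, the enolate carbon is held on the face the hydrogen left and should collapse there before the oxocarbenium ion can turn. Site selectivity is needed against the C5 methylene of the nonenone chain (cyclopentanone formation) and is secured by the two oxygens, which make the acetal C–H bond the most hydridic 1,5 C–H bond in the molecule. Chemoselectivity is needed against six-membered oxonium ylide formation at the ring B oxygen and against collapse through the enolate oxygen; Rh2(OAc)4 or, if it proves too electrophilic, the carboxamidate Rh2(NHCOCH3)4, together with high dilution and slow addition, is chosen for this. The terminal alkene is too remote for cyclopropanation.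

Step 7
Reactants: 12 (2S,5R,7S)-2-(hex-5-en-1-yl)-7-methyl-1,6-dioxaspiro[4.4]nonan-3-one
Product: 13 (2S,5R,7S)-2-(hex-5-en-1-yl)-7-methyl-1,6-dioxaspiro[4.4]nonan-3-ol (both C3 epimers)
Conditions: NaBH4, MeOH–CH2Cl2, −78 → −40 °C
Reagents that add atoms: none
Why: Borohydride reduction at low temperature removes the carbonyl group before enolisation towards C4 can expel a ketal oxygen (retro-oxa-Michael opening to a 3(2H)-furanone) or enolisation towards C2 can epimerise that centre; the configuration of the new carbinol carbon is irrelevant because it is removed in step 9, so the C3 epimers are carried on together.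

Step 8
Reactants: 13 (2S,5R,7S)-2-(hex-5-en-1-yl)-7-methyl-1,6-dioxaspiro[4.4]nonan-3-ol
Product: 15 O-[(2S,5R,7S)-2-(hex-5-en-1-yl)-7-methyl-1,6-dioxaspiro[4.4]nonan-3-yl] S-methyl carbonodithioate, via sodium xanthate salt 14 (not isolated)
Conditions: NaH, imidazole (cat.), CS2, THF, 0 °C → rt; then MeI
Reagents that add atoms: carbon disulfide, S=C=S; iodomethane, CI
Why: Standard xanthate formation: the sodium alkoxide adds to CS2 and the dithiocarbonate salt 14 is S-methylated; the medium is basic throughout, which the spiroketal tolerates.

Step 9
Reactants: 15 O-[(2S,5R,7S)-2-(hex-5-en-1-yl)-7-methyl-1,6-dioxaspiro[4.4]nonan-3-yl] S-methyl carbonodithioate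
Product: 16 (2S,5R,7S)-2-(hex-5-en-1-yl)-7-methyl-1,6-dioxaspiro[4.4]nonane
Conditions: Bu3SnH, AIBN (cat.), toluene, 90 °C
Reagents that add atoms: none
Why: Barton–McCombie deoxygenation: the stannyl radical adds to the thiocarbonyl sulfur, the C3–O bond fragments to a secondary ring radical and this is quenched by Bu3SnH; ring opening by beta-scission is slow for an unstrained tetrahydrofuranyl radical, and cyclisation onto the chain alkene would need a seven-membered ring and cannot compete with hydrogen transfer at normal tin hydride concentration. The conditions are neutral, so C5 is safe.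

Step 10
Reactants: 17 1-iodo-3,5-dimethoxybenzene
Product: 19 2-iodo-4,6-dimethoxybenzaldehyde, via aryl iminium salt 18 (not isolated)
Conditions: POCl3, DMF, 0 → 80 °C; then H2O
Reagents that add atoms: N,N-dimethylformamide, CN(C)C=O; water, O
Why: Vilsmeier–Haack formylation: the chloroiminium ion attacks the arene at C2, which is para to one methoxy group and ortho to the other, in preference to C4, which is ortho to both and flanked by two methoxy groups, as is known for the bromo analogue; hydrolysis of iminium salt 18 gives the aldehyde, and a minor 4-iodo-2,6-dimethoxy isomer would be removed by crystallisation.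

Step 11
Reactants: 19 2-iodo-4,6-dimethoxybenzaldehyde
Product: 20 2-iodo-4,6-dimethoxybenzoic acid
Conditions: NaClO2, NaH2PO4, 2-methylbut-2-ene, t-BuOH–H2O, rt
Reagents that add atoms: sodium chlorite, [Na+].[O-]Cl=O
Why: Pinnick (Lindgren) oxidation converts the hindered, electron-rich aldehyde into the acid without touching the C–I bond; 2-methylbut-2-ene traps hypochlorous acid so that the activated ring is not chlorinated.

Step 12
Reactants: 20 2-iodo-4,6-dimethoxybenzoic acid
Product: 21 methyl 2-iodo-4,6-dimethoxybenzoate
Conditions: MeI, K2CO3, DMF, rt
Reagents that add atoms: iodomethane, CI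
Why: Carboxylate O-alkylation (SN2 on iodomethane) esterifies an acid whose two ortho substituents would make Fischer esterification slow.

Step 13
Reactants: 16 (2S,5R,7S)-2-(hex-5-en-1-yl)-7-methyl-1,6-dioxaspiro[4.4]nonane; 21 methyl 2-iodo-4,6-dimethoxybenzoate
Product: 23 methyl 2,4-dimethoxy-6-{7-[(2S,5R,7S)-7-methyl-1,6-dioxaspiro[4.4]nonan-2-yl]heptanoyl}benzoate, via B-alkyl-9-BBN borane 22 (not isolated)
Conditions: 9-BBN-H, THF, 0 °C → rt; then 21, Pd(PPh3)4 (5 mol%), K3PO4, CO (1 atm), THF–benzene, rt → 50 °C
Reagents that add atoms: carbon monoxide, [C-]#[O+]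
Why: Carbonylative B-alkyl Suzuki–Miyaura coupling: 9-BBN-H adds anti-Markovnikov to the terminal alkene; zerovalent palladium inserts into the C–I bond of 21, CO insertion gives the aroylpalladium species, the phosphate-activated borane 22 transfers its primary alkyl group and reductive elimination gives the ketone. The medium is basic and holds no Lewis acid stronger than the borane, so the spiroketal is not at risk, and no stereocentre is formed.

Step 14
Reactants: 23 methyl 2,4-dimethoxy-6-{7-[(2S,5R,7S)-7-methyl-1,6-dioxaspiro[4.4]nonan-2-yl]heptanoyl}benzoate
Product: 25 (3R)-5,7-dimethoxy-3-{6-[(2S,5R,7S)-7-methyl-1,6-dioxaspiro[4.4]nonan-2-yl]hexyl}-2-benzofuran-1(3H)-one (target), via (1R)-hydroxy ester 24 (not isolated)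
Conditions: RuCl[(R,R)-TsDPEN](p-cymene) (2 mol%), HCO2Na, H2O–MeOH, 40 °C; K2CO3, MeOH, rt if lactonisation is incomplete
Reagents that add atoms: none
Why: Noyori–Ikariya asymmetric transfer hydrogenation of an aryl alkyl ketone, a reaction known to turn 2-acylbenzoates into 3-alkylphthalides: the ruthenium hydride and the ligand N–H deliver hydrogen to the carbonyl group through an outer-sphere six-membered transition state in which the arene lies against the cymene ligand, so the R,R ligand should give the 1R alkoxide of 24 (C3 of the lactone), which closes onto the neighbouring ester (5-exo-trig acyl substitution). The aqueous formate medium is neutral to basic, so C5 is not equilibrated; should the ortho ester reverse the facial sense, the S,S ligand is used.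

## Compound list

1 | 5-bromopent-1-ene | C=CCCCBr | starting material
2 | methyl (2S)-oxirane-2-carboxylate (methyl (S)-glycidate) | COC(=O)[C@@H]1CO1 | starting material
3 | pent-4-enylmagnesium bromide | C=CCCC[Mg]Br | intermediate (not isolated)
4 | methyl (2S)-2-hydroxyoct-7-enoate | C=CCCCC[C@H](O)C(=O)OC | intermediate
5 | (S)-gamma-valerolactone | C[C@H]1CCC(=O)O1 | starting material
6 | diisobutylaluminium (5S)-5-methyltetrahydrofuran-2-olate | C[C@H]1CCC(O[Al](CC(C)C)CC(C)C)O1 | intermediate (not isolated)
7 | (5S)-5-methyltetrahydrofuran-2-yl acetate (both anomers) | C[C@H]1CCC(OC(C)=O)O1 | intermediate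
8 | methyl (2S)-2-{[(2S,5S)-5-methyltetrahydrofuran-2-yl]oxy}oct-7-enoate | C=CCCCC[C@H](O[C@H]1CC[C@H](C)O1)C(=O)OC | intermediate
9 | potassium (2S)-2-{[(2S,5S)-5-methyltetrahydrofuran-2-yl]oxy}oct-7-enoate | C=CCCCC[C@H](O[C@H]1CC[C@H](C)O1)C(=O)[O-].[K+] | intermediate
10 | (2S)-2-{[(2S,5S)-5-methyltetrahydrofuran-2-yl]oxy}oct-7-enoic isobutyl carbonic anhydride | C=CCCCC[C@H](O[C@H]1CC[C@H](C)O1)C(=O)OC(=O)OCC(C)C | intermediate (not isolated)
11 | (3S)-1-diazo-3-{[(2S,5S)-5-methyltetrahydrofuran-2-yl]oxy}non-8-en-2-one | C=CCCCC[C@H](O[C@H]1CC[C@H](C)O1)C(=O)C=[N+]=[N-] | intermediate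
12 | (2S,5R,7S)-2-(hex-5-en-1-yl)-7-methyl-1,6-dioxaspiro[4.4]nonan-3-one | C=CCCCC[C@H]1C(=O)C[C@@]2(CC[C@H](C)O2)O1 | intermediate
13 | (2S,5R,7S)-2-(hex-5-en-1-yl)-7-methyl-1,6-dioxaspiro[4.4]nonan-3-ol (C3 epimers) | C=CCCCC[C@H]1C(O)C[C@@]2(CC[C@H](C)O2)O1 | intermediate
14 | sodium O-[(2S,5R,7S)-2-(hex-5-en-1-yl)-7-methyl-1,6-dioxaspiro[4.4]nonan-3-yl] carbonodithioate | C=CCCCC[C@H]1C(OC(=S)[S-])C[C@@]2(CC[C@H](C)O2)O1.[Na+] | intermediate (not isolated)
15 | O-[(2S,5R,7S)-2-(hex-5-en-1-yl)-7-methyl-1,6-dioxaspiro[4.4]nonan-3-yl] S-methyl carbonodithioate (C3 epimers) | C=CCCCC[C@H]1C(OC(=S)SC)C[C@@]2(CC[C@H](C)O2)O1 | intermediate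
16 | (2S,5R,7S)-2-(hex-5-en-1-yl)-7-methyl-1,6-dioxaspiro[4.4]nonane | C=CCCCC[C@H]1CC[C@@]2(CC[C@H](C)O2)O1 | intermediate
17 | 1-iodo-3,5-dimethoxybenzene | COc1cc(I)cc(OC)c1 | starting material
18 | [(2-iodo-4,6-dimethoxyphenyl)methylidene]dimethylammonium dichlorophosphate | COc1cc(I)c(C=[N+](C)C)c(OC)c1.[O-]P(=O)(Cl)Cl | intermediate (not isolated)
19 | 2-iodo-4,6-dimethoxybenzaldehyde | COc1cc(I)c(C=O)c(OC)c1 | intermediate
20 | 2-iodo-4,6-dimethoxybenzoic acid | COc1cc(I)c(C(=O)O)c(OC)c1 | intermediate
21 | methyl 2-iodo-4,6-dimethoxybenzoate | COC(=O)c1c(I)cc(OC)cc1OC | intermediate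
22 | 9-{6-[(2S,5R,7S)-7-methyl-1,6-dioxaspiro[4.4]nonan-2-yl]hexyl}-9-borabicyclo[3.3.1]nonane | C1CCC2CCCC1B2CCCCCC[C@H]1CC[C@@]3(CC[C@H](C)O3)O1 | intermediate (not isolated)
23 | methyl 2,4-dimethoxy-6-{7-[(2S,5R,7S)-7-methyl-1,6-dioxaspiro[4.4]nonan-2-yl]heptanoyl}benzoate | COC(=O)c1c(OC)cc(OC)cc1C(=O)CCCCCC[C@H]1CC[C@@]2(CC[C@H](C)O2)O1 | intermediate
24 | methyl 2-{(1R)-1-hydroxy-7-[(2S,5R,7S)-7-methyl-1,6-dioxaspiro[4.4]nonan-2-yl]heptyl}-4,6-dimethoxybenzoate | COC(=O)c1c(OC)cc(OC)cc1[C@H](O)CCCCCC[C@H]1CC[C@@]2(CC[C@H](C)O2)O1 | intermediate (not isolated)
25 | (3R)-5,7-dimethoxy-3-{6-[(2S,5R,7S)-7-methyl-1,6-dioxaspiro[4.4]nonan-2-yl]hexyl}-2-benzofuran-1(3H)-one | COc1cc(OC)c2c(c1)[C@@H](CCCCCC[C@H]1CC[C@@]3(CC[C@H](C)O3)O1)OC2=O | target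

## Step count and least certain steps

Total: 14 steps. Longest linear sequence: 10 steps (steps 1, 3, 4, 5, 6, 7, 8, 9, 13, 14). Steps 2 and 10–12 are side branches.

**Step 6 (key step, proposed new method).** Three processes may take over: capture of the carbene by the ring B oxygen lone pair (six-membered oxonium ylide, then 1,2-shift with ring expansion); hydride transfer followed by collapse through the enolate oxygen instead of carbon; and insertion into the C5 methylene of the chain. All three are plausible because the acetal is both the best hydride donor and the carrier of a second Lewis-basic oxygen. Partial loss of retention through a free oxocarbenium ion would in addition erode C5.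

The fallback uses known chemistry, sets out from 4 and returns at 16. Ester 4 would be reduced with LiAlH4 to (S)-oct-7-ene-1,2-diol F1, tosylated at the primary hydroxyl (TsCl, Bu2SnO cat., Et3N) to (S)-2-hydroxyoct-7-en-1-yl tosylate F2 and closed with K2CO3 in MeOH to (S)-1,2-epoxyoct-7-ene F3. Acetone N,N-dimethylhydrazone A1 would be lithiated with n-BuLi and alkylated with (S)-propylene oxide A2 to (S)-5-hydroxyhexan-2-one N,N-dimethylhydrazone F4. This would be lithiated again at its methyl group and alkylated with F3 to (2S,8S)-2,8-dihydroxytetradec-13-en-5-one N,N-dimethylhydrazone F5. Hydrolysis with aqueous oxalic acid, with spontaneous spiroketalisation, should give 16 together with its C5 epimer (2S,5S,7S)-2-(hex-5-en-1-yl)-7-methyl-1,6-dioxaspiro[4.4]nonane F6. The two would be separated by chromatography and F6 re-equilibrated with acid and recycled.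

**Step 3.** The acetalisation is expected to be unselective, and separation of the two anomers of an oily ester may be incomplete; slow anomerisation on silica would also erode the purity on which C5 depends. The fallback moves the separation to a later compound class; it sets out from 4 and 7 and returns at 11. The unseparated mixture of 8 and its cis anomer, methyl (2S)-2-{[(2R,5S)-5-methyltetrahydrofuran-2-yl]oxy}oct-7-enoate F7, would be taken through steps 4 and 5 via the cis potassium salt F8 and the cis mixed anhydride F9 to a mixture of 11 and the cis diazoketone F10. Separation would then be done on the polar diazoketones on base-washed silica, and only 11 would be taken into step 6.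

**Step 13.** Direct (non-carbonylative) coupling may outrun CO insertion, and base-induced cyclisation of the 2-acylbenzoate product to an indanedione is possible. The fallback builds the ketone from an acyl donor instead of CO; it sets out from 16 and returns at 23. Hydroformylation of 16 (Rh(acac)(CO)2, Xantphos, CO/H2) would give 7-[(2S,5R,7S)-7-methyl-1,6-dioxaspiro[4.4]nonan-2-yl]heptanal F11. Pinnick oxidation would give the heptanoic acid F12, and EDC/DMAP/EtSH its S-ethyl thioester F13. Fukuyama coupling (PdCl2(PPh3)2, THF) of F13 with [3,5-dimethoxy-2-(methoxycarbonyl)phenyl]zinc iodide F14, made from 21 with zinc dust and LiCl, should give 23.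

**Step 14.** The ortho ester and the two methoxy groups may weaken or reverse the facial discrimination of the catalyst. Reduction of the electron-rich ketone may also be slow. Any C3 epimer formed is unlikely to be removable. The fallback sets the carbinol centre on a ketone without the ortho ester and introduces the lactone carbonyl afterwards; it sets out from 16 (through 22) and from 17 and returns at 25. Bromination of 17 with NBS would give 2-bromo-1-iodo-3,5-dimethoxybenzene F15. Carbonylative coupling of 22 with F15 at the C–I bond, as in step 13, would give 1-(2-bromo-3,5-dimethoxyphenyl)-7-[(2S,5R,7S)-7-methyl-1,6-dioxaspiro[4.4]nonan-2-yl]heptan-1-one F16. Corey–Bakshi–Shibata reduction ((S)-methyl oxazaborolidine, catecholborane, −40 °C) would give the (1R)-bromo alcohol F17. Palladium-catalysed intramolecular alkoxycarbonylation (Pd(OAc)2, dppf, CO, K2CO3, DMF, 90 °C) should then close the lactone to 25.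

## Further compounds

F1 | step 6 | (S)-oct-7-ene-1,2-diol | C=CCCCC[C@H](O)CO
F2 | step 6 | (S)-2-hydroxyoct-7-en-1-yl 4-methylbenzenesulfonate | C=CCCCC[C@H](O)COS(=O)(=O)c1ccc(C)cc1
F3 | step 6 | (S)-1,2-epoxyoct-7-ene | C=CCCCC[C@H]1CO1
F4 | step 6 | (S)-5-hydroxyhexan-2-one N,N-dimethylhydrazone | CC(CC[C@H](C)O)=NN(C)C
F5 | step 6 | (2S,8S)-2,8-dihydroxytetradec-13-en-5-one N,N-dimethylhydrazone | C=CCCCC[C@H](O)CCC(CC[C@H](C)O)=NN(C)C
F6 | step 6 | (2S,5S,7S)-2-(hex-5-en-1-yl)-7-methyl-1,6-dioxaspiro[4.4]nonane | C=CCCCC[C@H]1CC[C@]2(CC[C@H](C)O2)O1
F7 | step 3 | methyl (2S)-2-{[(2R,5S)-5-methyltetrahydrofuran-2-yl]oxy}oct-7-enoate | C=CCCCC[C@H](O[C@@H]1CC[C@H](C)O1)C(=O)OC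
F8 | step 3 | potassium (2S)-2-{[(2R,5S)-5-methyltetrahydrofuran-2-yl]oxy}oct-7-enoate | C=CCCCC[C@H](O[C@@H]1CC[C@H](C)O1)C(=O)[O-].[K+]
F9 | step 3 | (2S)-2-{[(2R,5S)-5-methyltetrahydrofuran-2-yl]oxy}oct-7-enoic isobutyl carbonic anhydride | C=CCCCC[C@H](O[C@@H]1CC[C@H](C)O1)C(=O)OC(=O)OCC(C)C
F10 | step 3 | (3S)-1-diazo-3-{[(2R,5S)-5-methyltetrahydrofuran-2-yl]oxy}non-8-en-2-one | C=CCCCC[C@H](O[C@@H]1CC[C@H](C)O1)C(=O)C=[N+]=[N-]
F11 | step 13 | 7-[(2S,5R,7S)-7-methyl-1,6-dioxaspiro[4.4]nonan-2-yl]heptanal | O=CCCCCCC[C@H]1CC[C@@]2(CC[C@H](C)O2)O1
F12 | step 13 | 7-[(2S,5R,7S)-7-methyl-1,6-dioxaspiro[4.4]nonan-2-yl]heptanoic acid | OC(=O)CCCCCC[C@H]1CC[C@@]2(CC[C@H](C)O2)O1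
F13 | step 13 | S-ethyl 7-[(2S,5R,7S)-7-methyl-1,6-dioxaspiro[4.4]nonan-2-yl]heptanethioate | CCSC(=O)CCCCCC[C@H]1CC[C@@]2(CC[C@H](C)O2)O1
F14 | step 13 | [3,5-dimethoxy-2-(methoxycarbonyl)phenyl]zinc iodide | COC(=O)c1c([Zn]I)cc(OC)cc1OC
F15 | step 14 | 2-bromo-1-iodo-3,5-dimethoxybenzene | COc1cc(I)c(Br)c(OC)c1
F16 | step 14 | 1-(2-bromo-3,5-dimethoxyphenyl)-7-[(2S,5R,7S)-7-methyl-1,6-dioxaspiro[4.4]nonan-2-yl]heptan-1-one | COc1cc(OC)c(Br)c(c1)C(=O)CCCCCC[C@H]1CC[C@@]2(CC[C@H](C)O2)O1
F17 | step 14 | (1R)-1-(2-bromo-3,5-dimethoxyphenyl)-7-[(2S,5R,7S)-7-methyl-1,6-dioxaspiro[4.4]nonan-2-yl]heptan-1-ol | COc1cc(OC)c(Br)c(c1)[C@@H](CCCCCC[C@H]1CC[C@@]2(CC[C@H](C)O2)O1)O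
A1 | alternative 1 | acetone N,N-dimethylhydrazone | CC(C)=NN(C)C
A2 | alternative 1 | (S)-propylene oxide | C[C@H]1CO1
A3 | alternative 1 | (S)-1,2-epoxydec-9-ene | C=CCCCCCC[C@H]1CO1
A4 | alternative 1 | (2S,8S)-2,8-dihydroxyhexadec-15-en-5-one N,N-dimethylhydrazone | C=CCCCCCC[C@H](O)CCC(CC[C@H](C)O)=NN(C)C
A5 | alternative 1 | (2S,7S)-7-methyl-2-(oct-7-en-1-yl)-1,6-dioxaspiro[4.4]nonane (both C5 epimers) | C=CCCCCCC[C@H]1CCC2(CC[C@H](C)O2)O1
A6 | alternative 2 | methyl (4R)-4-(tert-butyldimethylsilyloxy)-10-[(2S,5R,7S)-7-methyl-1,6-dioxaspiro[4.4]nonan-2-yl]dec-2-ynoate | COC(=O)C#C[C@H](O[Si](C)(C)C(C)(C)C)CCCCCC[C@H]1CC[C@@]2(CC[C@H](C)O2)O1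
A7 | alternative 2 | 1,3-dimethoxy-1-(trimethylsilyloxy)buta-1,3-diene | COC(=C)C=C(OC)O[Si](C)(C)C
A8 | alternative 2 | methyl 2-hydroxy-4-methoxy-6-{(1R)-1-(tert-butyldimethylsilyloxy)-7-[(2S,5R,7S)-7-methyl-1,6-dioxaspiro[4.4]nonan-2-yl]heptyl}benzoate | COC(=O)c1c(O)cc(OC)cc1[C@H](O[Si](C)(C)C(C)(C)C)CCCCCC[C@H]1CC[C@@]2(CC[C@H](C)O2)O1
A9 | alternative 3 | (3R)-3-[(5S,6E,13S)-5,13-dihydroxy-10-oxotetradec-6-en-1-yl]-5,7-dimethoxy-2-benzofuran-1(3H)-one | COc1cc(OC)c2c(c1)[C@@H](CCCC[C@H](O)/C=C/CCC(=O)CC[C@H](C)O)OC2=O
A10 | alternative 3 | (3R)-3-{(5S,6E)-5-hydroxy-9-[(5S)-2-hydroxy-5-methyltetrahydrofuran-2-yl]non-6-en-1-yl}-5,7-dimethoxy-2-benzofuran-1(3H)-one (both epimers at the hemiketal carbon) | COc1cc(OC)c2c(c1)[C@@H](CCCC[C@H](O)/C=C/CCC1(O)CC[C@H](C)O1)OC2=O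
A11 | alternative 3 | (3R)-5,7-dimethoxy-3-{(5E)-6-[(2R,5R,7S)-7-methyl-1,6-dioxaspiro[4.4]nonan-2-yl]hex-5-en-1-yl}-2-benzofuran-1(3H)-one (ring A C2 arranged in space as in the target; the descriptor is R only because the alkenyl group outranks the ring carbon) | COc1cc(OC)c2c(c1)[C@@H](CCCC/C=C/[C@H]1CC[C@@]3(CC[C@H](C)O3)O1)OC2=O
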